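**Plan**
- Structural feature: the oxolane O1–C2–C3–C4–C5 carries ring A (4-hydroxy-3-methoxyphenyl) at C2, a methyl at C3 and, through C7′H2, ring B (4-hydroxy-3,5-dimethoxyphenyl) at C4. C3–C4 joins the β-carbons (C8, C8′) of two phenylpropanoid units. O1–C2 is a benzylic C–O bond para to the ring A phenol, the mark of an oxygen nucleophile caught by a ring A quinone methide.
- Retrosynthesis: C5 is raised to a lactone carbonyl, C4–C7′ to an alkene, and ring A is given a bromine ortho to its phenol. C3–C4 and O1–C2 are then cut together, which leads to (E)-5-bromoisoeugenol and sinapic acid.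
- Forward: eugenol gives the bromopropenylphenol in two steps. Ag2O unites it with sinapic acid (C3–C4), the carboxyl closes the only new ring (O1–C2), and proton loss from C4 ends at a benzylidene lactone. Silylation, resolution, hydrogenation/epimerisation, two-stage lactone-to-oxolane reduction and desilylation follow.
- Stereochemistry: C3 is formed racemic in the radical union and C2 follows it (closure anti to the methyl, 2,3-trans). C4 is set afterwards by enolate equilibration to the all-trans lactone. The absolute sense comes from chromatographic resolution of the silylated bromolactone.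
- Design points: the acid level at C5 makes the ring closure the one known from cinnamic acid dimerisation and makes C4 correctable. The bromine closes the 8–5 channel of ring A, allows the absolute configuration to be read by X-ray analysis, and leaves during the hydrogenation.

Key step: step 3

Remark: every compound between the coupling and the resolution is a racemate; its name carries (±) and its SMILES shows the enantiomer that is carried on.
Remark: the Why lines keep the locants of the target oxolane (C5 is the lactone carbonyl carbon); systematic names use their own locants.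

**Step 1**
Reactants: 1 eugenol (4-allyl-2-methoxyphenol)
Product: 2 6-bromoeugenol (4-allyl-2-bromo-6-methoxyphenol)
Conditions: NBS (1.0 equiv), i-Pr2NH (10 mol %), CH2Cl2, 0 °C
Reagents that add atoms: N-bromosuccinimide, O=C1CCC(=O)N1Br
Why: Electrophilic aromatic substitution (amine-catalysed ortho-bromination of a phenol with NBS): the phenol directs to its only free ortho position, the para position being taken by the allyl group, and the isolated terminal alkene is far less nucleophilic than the activated ring.

**Step 2**
Reactants: 2 6-bromoeugenol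
Product: 3 (E)-5-bromoisoeugenol (2-bromo-6-methoxy-4-[(E)-prop-1-enyl]phenol)
Conditions: RuHCl(CO)(PPh3)3 (1 mol %), toluene, 90 °C
Reagents that add atoms: none
Why: Ruthenium hydride catalysed alkene isomerisation (hydrometalation and β-hydride elimination) moves the double bond into conjugation with the arene and should give the more stable E isomer, while the phenol and the aryl bromide are spectators.

**Step 3**
Reactants: 3 (E)-5-bromoisoeugenol; 4 sinapic acid ((E)-3-(4-hydroxy-3,5-dimethoxyphenyl)prop-2-enoic acid)
Product: 7 (±)-(3E,4R,5R)-5-(3-bromo-4-hydroxy-5-methoxyphenyl)-3-(4-hydroxy-3,5-dimethoxybenzylidene)-4-methyloxolan-2-one, via bis(quinone methide) acid 5 (not isolated), via ring B quinone methide lactone 6 (not isolated)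
Conditions: 3 (3 equiv), Ag2O (2.2 equiv), 4 Å MS, acetone/CH2Cl2, 0 °C to rt, dark, 4 added over 6 h; filtration through Celite
Reagents that add atoms: none
Why: Proposed new method: Ag2O (monovalent silver) removes one electron and one proton from each free phenol, the two phenoxyl radicals, which carry spin at C8 of 3 and C8′ of 4, combine to C3–C4 and give bis(quinone methide) 5, the carboxyl oxygen adds to C2 of the ring A quinone methide (O1–C2, ring A rearomatises) to give 6, and loss of the C4 proton, acidified by the lactone carbonyl and the ring B quinone methide, rearomatises ring B to 7. The closest known reaction types are the oxidative 8–8′ dimerisation of sinapic and ferulic acid to bis-lactones, where each carboxyl closes on the quinone methide of the other half in just this way, and the Ag2O coupling of propenylphenols; the crossed union of an acid with a propenylphenol is the untested part. The one ring formed, the oxolan-2-one, closes in the 5-exo-trig mode, since the C2=C(ring A) bond that is attacked lies outside the new ring. C3 arises in the radical union with no facial bias, so 7 is racemic and step 5 supplies the absolute sense; C2 is controlled by C3, because the carboxyl reaches the quinone methide from the side away from the C3 methyl and because the closure is reversible enough to settle on the more stable 2,3-trans lactone; the configuration that C4 has in 5 and 6 is given up on purpose and is set in step 6. Cross- over homo-coupling is what the step needs most, and it is served by pairing an electron-poor C8′ radical (next to CO2H) with an electron-rich C8 radical, by the acceptor on ring B, which offsets its second methoxy group so that both phenols should be oxidised at comparable rates, and by slow addition of 4 to an excess of 3. The 8–8′ regiochemistry is secured by the substrate, since all four positions ortho to the two phenols are occupied (OMe, OMe, OMe, Br), which shuts every 8–5 channel and leaves only 8–O–4 ethers as competing modes.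

**Step 4**
Reactants: 7 (±)-benzylidene lactone
Product: 8 (±)-(3E,4R,5R)-5-[3-bromo-4-(tert-butyldimethylsilyloxy)-5-methoxyphenyl]-3-[4-(tert-butyldimethylsilyloxy)-3,5-dimethoxybenzylidene]-4-methyloxolan-2-one
Conditions: TBSCl (3 equiv), imidazole (6 equiv), DMF, 0 °C to rt
Reagents that add atoms: tert-butyldimethylsilyl chloride, CC(C)(C)[Si](C)(C)Cl
Why: Imidazole-promoted silylation of phenols is mild enough not to open the γ-(4-hydroxyaryl) lactone through its phenoxide, and capping both phenols makes the later base, hydride and Lewis acid steps safe.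

**Step 5**
Reactants: 8 (±)-bis-silyl benzylidene lactone
Product: 9 (3E,4R,5R)-enantiomer of 8, enantiopure
Conditions: preparative HPLC, amylose tris(3,5-dimethylphenylcarbamate) on silica, hexane/i-PrOH, rt
Reagents that add atoms: none
Why: Chromatographic resolution on a polysaccharide carbamate phase is routine for aryl lactones and lignans, neither C2 nor C3 is labile in the silylated lactone, and the bromine allows the absolute configuration of the collected enantiomer to be fixed by anomalous X-ray dispersion.

**Step 6**
Reactants: 9 (3E,4R,5R)-bis-silyl benzylidene lactone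
Product: 11 (3R,4R,5R)-5-[4-(tert-butyldimethylsilyloxy)-3-methoxyphenyl]-3-[4-(tert-butyldimethylsilyloxy)-3,5-dimethoxybenzyl]-4-methyloxolan-2-one (all-trans), via C4-epimeric lactone 10 (not isolated)
Conditions: H2 (1 atm), 10% Pd/C, Et3N, EtOAc, rt; filter, concentrate; DBU, dry toluene, 80 °C
Reagents that add atoms: none
Why: Heterogeneous catalytic hydrogenation saturates C4=C7′ and, with Et3N as HBr trap, hydrogenolyses the aryl C–Br bond, and base-mediated epimerisation through the lactone enolate then moves C4 to the thermodynamically preferred all-trans arrangement (benzyl anti to the C3 methyl), as is usual for α-benzyl lignan lactones.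

**Step 7**
Reactants: 11 all-trans lactone
Product: 12 (3R,4R,5R)-5-[4-(tert-butyldimethylsilyloxy)-3-methoxyphenyl]-3-[4-(tert-butyldimethylsilyloxy)-3,5-dimethoxybenzyl]-4-methyloxolan-2-ol (anomers)
Conditions: i-Bu2AlH (1.2 equiv), CH2Cl2, −78 °C; aq. Rochelle salt
Reagents that add atoms: none
Why: Partial reduction of a lactone with i-Bu2AlH stops at the aluminium hemiacetal at −78 °C and gives the lactol on work-up without touching C2, C3, C4 or the aryl silyl ethers.

**Step 8**
Reactants: 12 lactol
Product: 13 (2R,3R,4R)-2-[4-(tert-butyldimethylsilyloxy)-3-methoxyphenyl]-4-[4-(tert-butyldimethylsilyloxy)-3,5-dimethoxybenzyl]-3-methyloxolane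
Conditions: Et3SiH (3 equiv), BF3·OEt2 (1.5 equiv), CH2Cl2, −78 °C
Reagents that add atoms: none
Why: Ionic reduction of a lactol (BF3 ionises C5–OH to the cyclic oxocarbenium ion and Et3SiH delivers hydride) creates no stereocentre, and the low temperature together with the silylated ring A oxygen should keep the benzylic C2–O1 bond from ionising.

**Step 9**
Reactants: 13 bis-silyl oxolane
Product: 14 4-[(2R,3R,4R)-4-(4-hydroxy-3,5-dimethoxybenzyl)-3-methyloxolan-2-yl]-2-methoxyphenol (target)
Conditions: TBAF (2.5 equiv), AcOH (2.5 equiv), THF, 0 °C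
Reagents that add atoms: none
Why: Fluoride cleaves the two aryl silyl ethers (Si–F bond formation as driving force), acetic acid buffers the phenoxides, and the oxolane with its three stereocentres is inert to these conditions.

**Compound list**
1 | eugenol | C=CCc1ccc(O)c(OC)c1 | starting material
2 | 6-bromoeugenol | C=CCc1cc(Br)c(O)c(OC)c1 | intermediate
3 | (E)-5-bromoisoeugenol | C/C=C/c1cc(Br)c(O)c(OC)c1 | intermediate
4 | sinapic acid | COc1cc(/C=C/C(=O)O)cc(OC)c1O | starting material
5 | (±)-4-(3-bromo-5-methoxy-4-oxocyclohexa-2,5-dien-1-ylidene)-2-[(3,5-dimethoxy-4-oxocyclohexa-2,5-dien-1-ylidene)methyl]-3-methylbutanoic acid, epimers at C2 of the acid | C[C@@H](C=C1C=C(OC)C(=O)C(Br)=C1)C(C=C1C=C(OC)C(=O)C(OC)=C1)C(=O)O | intermediate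
6 | (±)-5-(3-bromo-4-hydroxy-5-methoxyphenyl)-3-[(3,5-dimethoxy-4-oxocyclohexa-2,5-dien-1-ylidene)methyl]-4-methyloxolan-2-one, 4,5-trans, epimers at C3 of the lactone | COc1cc([C@@H]2OC(=O)C(C=C3C=C(OC)C(=O)C(OC)=C3)[C@H]2C)cc(Br)c1O | intermediate
7 | (±)-(3E,4R,5R)-5-(3-bromo-4-hydroxy-5-methoxyphenyl)-3-(4-hydroxy-3,5-dimethoxybenzylidene)-4-methyloxolan-2-one | COc1cc([C@@H]2OC(=O)/C(=C/c3cc(OC)c(O)c(OC)c3)[C@H]2C)cc(Br)c1O | intermediate
8 | (±)-bis(tert-butyldimethylsilyl) ether of 7 | COc1cc([C@@H]2OC(=O)/C(=C/c3cc(OC)c(O[Si](C)(C)C(C)(C)C)c(OC)c3)[C@H]2C)cc(Br)c1O[Si](C)(C)C(C)(C)C | intermediate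
9 | (3E,4R,5R)-enantiomer of 8, enantiopure | COc1cc([C@@H]2OC(=O)/C(=C/c3cc(OC)c(O[Si](C)(C)C(C)(C)C)c(OC)c3)[C@H]2C)cc(Br)c1O[Si](C)(C)C(C)(C)C | intermediate
10 | (3S,4R,5R)-5-[4-(tert-butyldimethylsilyloxy)-3-methoxyphenyl]-3-[4-(tert-butyldimethylsilyloxy)-3,5-dimethoxybenzyl]-4-methyloxolan-2-one (3,4-cis) | COc1cc([C@@H]2OC(=O)[C@@H](Cc3cc(OC)c(O[Si](C)(C)C(C)(C)C)c(OC)c3)[C@H]2C)ccc1O[Si](C)(C)C(C)(C)C | intermediate
11 | (3R,4R,5R)-epimer of 10 (all-trans lactone) | COc1cc([C@@H]2OC(=O)[C@H](Cc3cc(OC)c(O[Si](C)(C)C(C)(C)C)c(OC)c3)[C@H]2C)ccc1O[Si](C)(C)C(C)(C)C | intermediate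
12 | (3R,4R,5R)-lactol from 11, anomers | COc1cc([C@@H]2OC(O)[C@H](Cc3cc(OC)c(O[Si](C)(C)C(C)(C)C)c(OC)c3)[C@H]2C)ccc1O[Si](C)(C)C(C)(C)C | intermediate
13 | (2R,3R,4R)-bis-silyl oxolane | COc1cc([C@@H]2OC[C@H](Cc3cc(OC)c(O[Si](C)(C)C(C)(C)C)c(OC)c3)[C@H]2C)ccc1O[Si](C)(C)C(C)(C)C | intermediate
14 | 4-[(2R,3R,4R)-4-(4-hydroxy-3,5-dimethoxybenzyl)-3-methyloxolan-2-yl]-2-methoxyphenol | COc1cc([C@@H]2OC[C@H](Cc3cc(OC)c(O)c(OC)c3)[C@H]2C)ccc1O | target

**Step count**
Total steps: 9. Longest linear sequence: 9 (1 to 14); sinapic acid 4 enters as bought in step 3.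

**Steps most likely to fail**

**Step 3.** Homo-coupling of either radical and 8–O–4 ether formation may outrun the crossed 8–8′ union, and silver-induced decarboxylation may drain the acid.

The fallback sets out from 3 and comes back at 9. It replaces steps 3 to 5 by known chemistry, and the absolute configuration then comes from a reagent-controlled crotylboration.
- 3 is silylated (TBSCl, imidazole, DMF) to silyl ether F1.
- Ozonolysis (O3, CH2Cl2/MeOH, −78 °C; Me2S) gives aldehyde F2. The same aldehyde is reached by silylating commercial 5-bromovanillin.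
- Brown crotylboration uses (E)-crotyl-B(Ipc)2 made from (−)-α-pinene ((E)-but-2-ene, n-BuLi/KOt-Bu, (+)-Ipc2BOMe, BF3·OEt2; THF, −78 °C; NaBO3·4H2O work-up). Through the chair transition state it should give the anti homoallylic alcohol F3, which sets C2 and C3.
- Hydroboration–oxidation (9-BBN, THF; NaBO3·4H2O) gives 1,4-diol F4.
- TEMPO/PhI(OAc)2 (CH2Cl2) oxidises the primary alcohol and then the lactol to trans lactone F5.
- Syringaldehyde is silylated (TBSCl, imidazole) to aldehyde F6.
- The lithium enolate of F5 (LiN(SiMe3)2, THF, −78 °C) adds to F6 anti to the methyl group and gives aldol adduct F7.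
- Mesylation and elimination (MsCl, Et3N; DBU, CH2Cl2) lead to 9.

**Step 6.** Hydrogenolysis of the benzylic C2–O1 bond of the lactone on palladium may compete with alkene saturation and debromination.

The fallback sets out from 9 and comes back at 11 without a hydrogenolysis-active metal.
- Conjugate reduction with copper hydride ([(Ph3P)CuH]6, toluene, rt), protonation of the enolate and equilibration with DBU (toluene, 80 °C) give bromolactone F8.
- Radical chain dehalogenation (Bu3SnH, AIBN, toluene, 80 °C) removes the bromine and gives 11.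

**Step 8.** Lewis acid ionisation of the benzylic C2–O1 bond may cause epimerisation at C2 or reductive ring opening.

The fallback sets out from 11 and comes back at 13. It replaces steps 7 and 8 and avoids cationic intermediates.
- LiAlH4 (THF, 0 °C) gives diol F9.
- Selective sulfonylation of the primary hydroxyl (TsCl, Et3N, cat. DMAP, CH2Cl2, 0 °C) gives monotosylate F10.
- KOt-Bu (THF, 0 °C) closes the ring by intramolecular Williamson etherification (5-exo-tet, O1–C5). The C2–O1 bond and its configuration stay untouched.

**Further compounds**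
F1 | step 3 | [2-bromo-6-methoxy-4-[(E)-prop-1-enyl]phenoxy](tert-butyl)dimethylsilane | C/C=C/c1cc(Br)c(O[Si](C)(C)C(C)(C)C)c(OC)c1
F2 | step 3 | 3-bromo-4-(tert-butyldimethylsilyloxy)-5-methoxybenzaldehyde | O=Cc1cc(Br)c(O[Si](C)(C)C(C)(C)C)c(OC)c1
F3 | step 3 | (1R,2R)-1-[3-bromo-4-(tert-butyldimethylsilyloxy)-5-methoxyphenyl]-2-methylbut-3-en-1-ol | COc1cc([C@H](O)[C@H](C)C=C)cc(Br)c1O[Si](C)(C)C(C)(C)C
F4 | step 3 | (1R,2R)-1-[3-bromo-4-(tert-butyldimethylsilyloxy)-5-methoxyphenyl]-2-methylbutane-1,4-diol | COc1cc([C@H](O)[C@H](C)CCO)cc(Br)c1O[Si](C)(C)C(C)(C)C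
F5 | step 3 | (4R,5R)-5-[3-bromo-4-(tert-butyldimethylsilyloxy)-5-methoxyphenyl]-4-methyloxolan-2-one | COc1cc([C@@H]2OC(=O)C[C@H]2C)cc(Br)c1O[Si](C)(C)C(C)(C)C
F6 | step 3 | 4-(tert-butyldimethylsilyloxy)-3,5-dimethoxybenzaldehyde | COc1cc(C=O)cc(OC)c1O[Si](C)(C)C(C)(C)C
F7 | step 3 | 3-[hydroxy(aryl)methyl] derivative of F5 (aryl = 4-(tert-butyldimethylsilyloxy)-3,5-dimethoxyphenyl), 3,4-trans-4,5-trans, carbinol epimers | COc1cc([C@@H]2OC(=O)[C@H](C(O)c3cc(OC)c(O[Si](C)(C)C(C)(C)C)c(OC)c3)[C@H]2C)cc(Br)c1O[Si](C)(C)C(C)(C)C
F8 | step 6 | (3R,4R,5R)-5-[3-bromo-4-(tert-butyldimethylsilyloxy)-5-methoxyphenyl]-3-[4-(tert-butyldimethylsilyloxy)-3,5-dimethoxybenzyl]-4-methyloxolan-2-one | COc1cc([C@@H]2OC(=O)[C@H](Cc3cc(OC)c(O[Si](C)(C)C(C)(C)C)c(OC)c3)[C@H]2C)cc(Br)c1O[Si](C)(C)C(C)(C)C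
F9 | step 8 | (1R,2R,3R)-1-[4-(tert-butyldimethylsilyloxy)-3-methoxyphenyl]-3-[4-(tert-butyldimethylsilyloxy)-3,5-dimethoxybenzyl]-2-methylbutane-1,4-diol | COc1cc([C@H](O)[C@H](C)[C@H](CO)Cc2cc(OC)c(O[Si](C)(C)C(C)(C)C)c(OC)c2)ccc1O[Si](C)(C)C(C)(C)C
F10 | step 8 | primary mono-p-toluenesulfonate of F9 | COc1cc([C@H](O)[C@H](C)[C@H](COS(=O)(=O)c2ccc(C)cc2)Cc2cc(OC)c(O[Si](C)(C)C(C)(C)C)c(OC)c2)ccc1O[Si](C)(C)C(C)(C)C
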